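**Retrosynthetic overview**

1. Feature: the six-carbon chain O–CH (ring A) → ring A lactone C=O → spiro carbon → ring B ketone → C(CH3) → ring C lactone C=O is the ring of an isobutyryl C-methyl phloroglucinol. The CH2–CH of ring B and the O–CMe2 of ring C are a C5 unit bridged across that ring.
2. Target 20 ⇒ spiro 2-acylcyclopentanone 18 (enolate hydroxylation, carbon-to-oxygen acyl shift) ⇒ prenyl β-diketone 17 (Mn(OAc)3/Cu(OAc)2 radical cyclisation) ⇒ tricyclic vinylogous ester 16 (retro-Claisen).
3. 16 ⇒ allyl adduct 14 (cross-metathesis) ⇒ aryl 1,1-dimethylallyl ether 12 by dearomative phenoxonium (5+2) cycloaddition, which closes ring B and the oxygen ring that becomes ring C and sets three stereocentres under a chiral trivalent-iodine oxidant.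
4. 12 ⇒ phloroglucinol, isobutyryl chloride, allyl bromide, 3-chloro-3-methylbut-1-yne and MeI. Allyl stands in for prenyl until after the oxidation, and the ether is placed before the C-methyl group so that the hydroxyl to be etherified is the unhindered one of the two ortho to the ketone.
5. Ring order: arene → ring B and oxygen ring (step 8) → ring C lactone (step 10) → carbocycle on the spiro carbon (step 11) → ring A lactone (step 12).

Key step: step 8

Assumption: which antipode of the chiral iodine reagent gives 14 and not its mirror image cannot be predicted for this substrate; the (R,R) reagent is written and the (S,S) reagent is taken if the first run shows the opposite sense.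

**Route**

Step 1
Reactants: 1 benzene-1,3,5-triol; 2 2-methylpropanoyl chloride
Product: 3 2-methyl-1-(2,4,6-trihydroxyphenyl)propan-1-one
Conditions: AlCl3, PhNO2/CH2Cl2, 0 to 60 °C; aq. HCl
Reagents that add atoms: 2-methylpropanoyl chloride (2), CC(C)C(=O)Cl
Why: Friedel–Crafts C-acylation of the symmetric triol should stop at the mono-ketone, because the first acyl group deactivates the ring.

Step 2
Reactants: 3 2-methyl-1-(2,4,6-trihydroxyphenyl)propan-1-one; 4 3-bromoprop-1-ene
Product: 5 2-methyl-1-[2,4,6-trihydroxy-3-(prop-2-en-1-yl)phenyl]propan-1-one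
Conditions: 4 (0.9 equiv), 1 M aq. KOH, 0 °C
Reagents that add atoms: 3-bromoprop-1-ene (4), C=CCBr
Why: C-alkylation of the phloroglucinolate in water goes to ring carbon, the two open positions of 3 are equivalent, and a deficit of halide holds back diallylation.

Step 3
Reactants: 5 2-methyl-1-[2,4,6-trihydroxy-3-(prop-2-en-1-yl)phenyl]propan-1-one
Product: 6 1-[2,6-dihydroxy-3-(prop-2-en-1-yl)-4-(triisopropylsilyloxy)phenyl]-2-methylpropan-1-one
Conditions: iPr3SiCl, imidazole, DMF, 0 °C
Reagents that add atoms: chlorotri(propan-2-yl)silane, CC(C)[Si](Cl)(C(C)C)C(C)C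
Why: Selective silylation of a phenol: the hydroxyl para to the ketone is the most acidic (vinylogous acid) and is not tied into the hydrogen bond to the carbonyl, so mono-silylation should go there.

Step 4
Reactants: 6 1-[2,6-dihydroxy-3-(prop-2-en-1-yl)-4-(triisopropylsilyloxy)phenyl]-2-methylpropan-1-one; 7 3-chloro-3-methylbut-1-yne
Product: 8 1-[2-hydroxy-6-(2-methylbut-3-yn-2-yloxy)-3-(prop-2-en-1-yl)-4-(triisopropylsilyloxy)phenyl]-2-methylpropan-1-one
Conditions: CuCl2·2H2O (cat.), DBU, MeCN, 0 °C
Reagents that add atoms: 3-chloro-3-methylbut-1-yne (7), CC(C)(Cl)C#C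
Why: Copper-catalysed O-alkylation of a phenol with a tertiary propargylic chloride; the ortho-hydroxyl next to the ring CH is open, whereas the one next to the allyl group is crowded and takes up the hydrogen bond to the ketone once its neighbour is etherified.

Step 5
Reactants: 8 1-[2-hydroxy-6-(2-methylbut-3-yn-2-yloxy)-3-(prop-2-en-1-yl)-4-(triisopropylsilyloxy)phenyl]-2-methylpropan-1-one
Product: 9 1-[2,4-dihydroxy-6-(2-methylbut-3-yn-2-yloxy)-3-(prop-2-en-1-yl)phenyl]-2-methylpropan-1-one
Conditions: Bu4NF, AcOH, THF, 0 °C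
Reagents that add atoms: none
Why: Fluoride cleavage of the aryl silyl ether leaves the propargylic ether, the alkyne and the alkene untouched.

Step 6
Reactants: 9 1-[2,4-dihydroxy-6-(2-methylbut-3-yn-2-yloxy)-3-(prop-2-en-1-yl)phenyl]-2-methylpropan-1-one; 10 iodomethane
Product: 11 1-[2,4-dihydroxy-5-methyl-6-(2-methylbut-3-yn-2-yloxy)-3-(prop-2-en-1-yl)phenyl]-2-methylpropan-1-one
Conditions: NaOMe (2.2 equiv), MeOH, 0 °C; 10 (1.1 equiv), 0 °C to rt
Reagents that add atoms: iodomethane (10), CI
Why: C-methylation of the acylphloroglucinol dianion in methanol should take the one ring carbon that still bears hydrogen and restore the arene, in preference to O-methylation and to dearomatising attack at the allyl-bearing carbon.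

Step 7
Reactants: 11 1-[2,4-dihydroxy-5-methyl-6-(2-methylbut-3-yn-2-yloxy)-3-(prop-2-en-1-yl)phenyl]-2-methylpropan-1-one
Product: 12 1-[2,4-dihydroxy-5-methyl-6-(2-methylbut-3-en-2-yloxy)-3-(prop-2-en-1-yl)phenyl]-2-methylpropan-1-one
Conditions: H2 (1 atm), Pd/CaCO3 poisoned with Pb(OAc)2, quinoline, EtOAc, 0 °C
Reagents that add atoms: none
Why: Lindlar semi-hydrogenation stops at the alkene and spares the allyl group; since the tertiary allylic aryl ether can ionise or undergo [3,3] shift, 12 is kept cold and acid-free and is used at once.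

Step 8
Reactants: 12 1-[2,4-dihydroxy-5-methyl-6-(2-methylbut-3-en-2-yloxy)-3-(prop-2-en-1-yl)phenyl]-2-methylpropan-1-one
Product: 14 (3S,3aR,5R)-2,2,3a-trimethyl-7-(2-methylpropanoyl)-5-(prop-2-en-1-yl)-2,3-dihydro-3,5-methano-1-benzofuran-4,6(3aH,5H)-dione, via phenoxonium cation 13 (not isolated)
Conditions: (R,R)-ArI(OAc)2 (Ar = 2,6-bis[(R)-1-(mesitylamino)-1-oxopropan-2-yloxy]phenyl; 1.1 equiv), CH2Cl2/(CF3)2CHOH 10:1, −40 °C
Reagents that add atoms: none
Why: Proposed new method: the one unchelated phenol, between the allyl-bearing and the methyl-bearing carbon, exchanges for acetate on iodine and loses the iodoarene to give the 2,4-dioxygenated pentadienyl (phenoxonium) cation 13, whose two termini add across the tethered vinyl group, CH2 to the allyl-bearing carbon and CH to the methyl-bearing carbon, before the chelated hydroxyl gives up its proton to leave the vinylogous ester. The closest known reaction type is the cationic (5+2) cycloaddition of oxidatively generated phenoxonium ions with electron-rich or more substituted alkenes to bicyclo[3.2.1]octenediones; an unactivated vinyl group on a two-atom oxygen tether and reagent-controlled enantioselection are not known, and the reasoning is that the first bond (CH2 to the allyl-bearing terminus) is Markovnikov and the second is capture of the resulting cation by the β-carbon of the enol ether that the tether oxygen itself provides. Ring B is closed as the five-membered ring of the (5+2) adduct (three ring carbons plus both vinyl carbons), and the dihydrofuran that becomes ring C is closed 5-exo at the internal vinyl carbon. Both bridgehead centres arise from addition across one face of the planar cation, the ring-fusion CH is forced endo by the two-atom tether, and the face, hence the absolute configuration of all three, is chosen by the chiral ligand sphere on iodine provided the alkene attacks while iodine is still on the phenol oxygen, which the weakly ionising CH2Cl2-rich medium is meant to favour. The step needs the vinyl group to beat capture by solvent or acetate, attack at the acyl-bearing carbon and oxidation of the second alkene: the fluorinated alcohol is non-nucleophilic, the acyl-bearing carbon is the least nucleophilic and most hindered partner, and the allyl group used in place of prenyl is too electron-poor to be oxidised by the reagent and cannot reach the far terminus without a bridgehead double bond. Low temperature holds back ionisation and [3,3] shift of the tertiary allylic ether.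

Step 9
Reactants: 14 (3S,3aR,5R)-2,2,3a-trimethyl-7-(2-methylpropanoyl)-5-(prop-2-en-1-yl)-2,3-dihydro-3,5-methano-1-benzofuran-4,6(3aH,5H)-dione; 15 2-methylbut-2-ene
Product: 16 (3S,3aR,5R)-2,2,3a-trimethyl-5-(3-methylbut-2-en-1-yl)-7-(2-methylpropanoyl)-2,3-dihydro-3,5-methano-1-benzofuran-4,6(3aH,5H)-dione
Conditions: (H2IMes)(PCy3)Cl2Ru=CHPh (second-generation Grubbs catalyst, 5 mol %), 15 (excess), CH2Cl2, 40 °C
Reagents that add atoms: 2-methylbut-2-ene (15), CC=C(C)C
Why: Olefin cross-metathesis of the terminal allyl group with 2-methylbut-2-ene transfers the isopropylidene unit to give the prenyl group; 14 holds no other alkene that can react and no stereocentre is touched.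

Step 10
Reactants: 16 (3S,3aR,5R)-2,2,3a-trimethyl-5-(3-methylbut-2-en-1-yl)-7-(2-methylpropanoyl)-2,3-dihydro-3,5-methano-1-benzofuran-4,6(3aH,5H)-dione
Product: 17 (3aS,5S,6aS)-3,3,6a-trimethyl-5-(3-methylbut-2-en-1-yl)-5-(4-methyl-3-oxopentanoyl)tetrahydro-1H-cyclopenta[c]furan-1,6(6aH)-dione
Conditions: LiOH (1.5 equiv), THF/H2O 3:1, 0 °C to rt; 1 M HCl, 0 °C
Reagents that add atoms: water, O
Why: Retro-Claisen cleavage: hydroxide adds to the alkoxy-bearing carbon of the alkoxymethylene-dione, the one carbon the endo oxygen is already bound to, and the adduct expels the doubly stabilised diketone enolate, which opens the strained bicyclo[3.2.1]octene to the cis-fused cyclopentanone γ-lactone (rings B and C) without touching a stereocentre, while loss of the tertiary alkoxide instead is undone on acidification.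

Step 11
Reactants: 17 (3aS,5S,6aS)-3,3,6a-trimethyl-5-(3-methylbut-2-en-1-yl)-5-(4-methyl-3-oxopentanoyl)tetrahydro-1H-cyclopenta[c]furan-1,6(6aH)-dione
Product: 18 (3aS,5S,6aS,3'R,4'R)-3,3,6a-trimethyl-3'-(2-methylpropanoyl)-4'-(prop-1-en-2-yl)tetrahydro-1H-spiro[cyclopenta[c]furan-5,1'-cyclopentane]-1,2',6(6aH)-trione
Conditions: Mn(OAc)3·2H2O (2.1 equiv), Cu(OAc)2·H2O (1.0 equiv), degassed AcOH, rt
Reagents that add atoms: none
Why: Oxidative radical cyclisation: trivalent manganese turns the β-diketone into the diacyl radical, which closes 5-exo onto the prenyl group, and divalent copper (re-oxidised by Mn(OAc)3) converts the tertiary radical into the isopropenyl alkene; the new CH centre should follow from the spiro centre, since the chain lies on the ring B face that carries the angular methyl and the CMe2 terminus turns toward the CH2–CH edge, away from that methyl and the ring B carbonyl.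

Step 12
Reactants: 18 (3aS,5S,6aS,3'R,4'R)-3,3,6a-trimethyl-3'-(2-methylpropanoyl)-4'-(prop-1-en-2-yl)tetrahydro-1H-spiro[cyclopenta[c]furan-5,1'-cyclopentane]-1,2',6(6aH)-trione
Product: 20 (3aS,5R,5'S,6'S,6aS)-3,3,6a-trimethyl-6'-(2-methylpropanoyl)-5'-(prop-1-en-2-yl)tetrahydro-1H-spiro[cyclopenta[c]furan-5,3'-oxane]-1,2',6(6aH)-trione, via α-hydroxy diketone 19 (not isolated)
Conditions: NaN(SiMe3)2 (1.05 equiv), THF, −78 °C; 3-phenyl-2-(phenylsulfonyl)oxaziridine (1.2 equiv), −78 to −20 °C; AcOH, −78 °C
Reagents that add atoms: 3-phenyl-2-(phenylsulfonyl)oxaziridine, O=S(=O)(c1ccccc1)N1OC1c1ccccc1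
Why: Enolate hydroxylation by a sulfonyloxaziridine followed by the α-ketol ester (carbon-to-oxygen acyl) rearrangement of the α-hydroxy β-diketone alkoxide: the alkoxide adds to the strained ring ketone, which is activated by the second ketone on the spiro carbon, the C–C bond breaks to give the δ-lactone enolate (ring A), and protonation at low temperature on the face away from the neighbouring isopropenyl group should place the isobutyryl group cis to it.

**Compound list**

1 | benzene-1,3,5-triol (phloroglucinol) | Oc1cc(O)cc(O)c1 | starting material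
2 | 2-methylpropanoyl chloride | CC(C)C(=O)Cl | starting material
3 | 2-methyl-1-(2,4,6-trihydroxyphenyl)propan-1-one | CC(C)C(=O)c1c(O)cc(O)cc1O | intermediate
4 | 3-bromoprop-1-ene (allyl bromide) | C=CCBr | starting material
5 | 2-methyl-1-[2,4,6-trihydroxy-3-(prop-2-en-1-yl)phenyl]propan-1-one | CC(C)C(=O)c1c(O)cc(O)c(CC=C)c1O | intermediate
6 | 1-[2,6-dihydroxy-3-(prop-2-en-1-yl)-4-(triisopropylsilyloxy)phenyl]-2-methylpropan-1-one | CC(C)C(=O)c1c(O)cc(O[Si](C(C)C)(C(C)C)C(C)C)c(CC=C)c1O | intermediate
7 | 3-chloro-3-methylbut-1-yne | CC(C)(Cl)C#C | starting material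
8 | 1-[2-hydroxy-6-(2-methylbut-3-yn-2-yloxy)-3-(prop-2-en-1-yl)-4-(triisopropylsilyloxy)phenyl]-2-methylpropan-1-one | CC(C)C(=O)c1c(OC(C)(C)C#C)cc(O[Si](C(C)C)(C(C)C)C(C)C)c(CC=C)c1O | intermediate
9 | 1-[2,4-dihydroxy-6-(2-methylbut-3-yn-2-yloxy)-3-(prop-2-en-1-yl)phenyl]-2-methylpropan-1-one | CC(C)C(=O)c1c(OC(C)(C)C#C)cc(O)c(CC=C)c1O | intermediate
10 | iodomethane | CI | starting material
11 | 1-[2,4-dihydroxy-5-methyl-6-(2-methylbut-3-yn-2-yloxy)-3-(prop-2-en-1-yl)phenyl]-2-methylpropan-1-one | CC(C)C(=O)c1c(OC(C)(C)C#C)c(C)c(O)c(CC=C)c1O | intermediate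
12 | 1-[2,4-dihydroxy-5-methyl-6-(2-methylbut-3-en-2-yloxy)-3-(prop-2-en-1-yl)phenyl]-2-methylpropan-1-one (key-step precursor, allyl in place of prenyl) | CC(C)C(=O)c1c(OC(C)(C)C=C)c(C)c(O)c(CC=C)c1O | intermediate
13 | phenoxonium (2,4-dioxygenated pentadienyl) cation of 12, carbonyl at the carbon between the allyl- and methyl-bearing carbons | C=CC[C+]1C(=O)C(C)=C(OC(C)(C)C=C)C(C(=O)C(C)C)=C1O | intermediate (not isolated)
14 | (3S,3aR,5R)-2,2,3a-trimethyl-7-(2-methylpropanoyl)-5-(prop-2-en-1-yl)-2,3-dihydro-3,5-methano-1-benzofuran-4,6(3aH,5H)-dione | CC(C)C(=O)C1=C2OC(C)(C)[C@H]3C[C@@](CC=C)(C1=O)C(=O)[C@@]23C | intermediate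
15 | 2-methylbut-2-ene | CC=C(C)C | starting material
16 | (3S,3aR,5R)-2,2,3a-trimethyl-5-(3-methylbut-2-en-1-yl)-7-(2-methylpropanoyl)-2,3-dihydro-3,5-methano-1-benzofuran-4,6(3aH,5H)-dione | CC(C)C(=O)C1=C2OC(C)(C)[C@H]3C[C@@](CC=C(C)C)(C1=O)C(=O)[C@@]23C | intermediate
17 | (3aS,5S,6aS)-3,3,6a-trimethyl-5-(3-methylbut-2-en-1-yl)-5-(4-methyl-3-oxopentanoyl)tetrahydro-1H-cyclopenta[c]furan-1,6(6aH)-dione (cis-fused rings B and C) | CC(C)C(=O)CC(=O)[C@]1(CC=C(C)C)C[C@@H]2C(C)(C)OC(=O)[C@]2(C)C1=O | intermediate
18 | (3aS,5S,6aS,3'R,4'R)-3,3,6a-trimethyl-3'-(2-methylpropanoyl)-4'-(prop-1-en-2-yl)tetrahydro-1H-spiro[cyclopenta[c]furan-5,1'-cyclopentane]-1,2',6(6aH)-trione (3'-centre epimerisable, drawn trans to isopropenyl) | C=C(C)[C@@H]1C[C@]2(C[C@@H]3C(C)(C)OC(=O)[C@]3(C)C2=O)C(=O)[C@H]1C(=O)C(C)C | intermediate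
19 | (3aS,5R,6aS,3'R,4'S)-3'-hydroxy-3,3,6a-trimethyl-3'-(2-methylpropanoyl)-4'-(prop-1-en-2-yl)tetrahydro-1H-spiro[cyclopenta[c]furan-5,1'-cyclopentane]-1,2',6(6aH)-trione (formed as its sodium alkoxide, hydroxyl anti to isopropenyl) | C=C(C)[C@@H]1C[C@]2(C[C@@H]3C(C)(C)OC(=O)[C@]3(C)C2=O)C(=O)[C@]1(O)C(=O)C(C)C | intermediate (not isolated)
20 | (3aS,5R,5'S,6'S,6aS)-3,3,6a-trimethyl-6'-(2-methylpropanoyl)-5'-(prop-1-en-2-yl)tetrahydro-1H-spiro[cyclopenta[c]furan-5,3'-oxane]-1,2',6(6aH)-trione (CNP0216954.1) | C=C(C)[C@@H]1C[C@]2(C[C@@H]3C(C)(C)OC(=O)[C@]3(C)C2=O)C(=O)O[C@@H]1C(=O)C(C)C | target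

**Step count and risks**

Total steps: 12. Longest linear sequence: 12 steps (1 → 20).

Steps most likely to fail:

1. Step 8 (proposed new method). The cation may leave iodine before the alkene engages, so that facial selectivity is lost. The tertiary allylic ether may ionise or undergo [3,3] shift before oxidation. Acetate or solvent may capture the cation. The fallback uses known chemistry and sets out from 3. C-Methylation with 10 (NaOMe, MeOH) should give 2-methyl-1-(2,4,6-trihydroxy-3-methylphenyl)propan-1-one F1. Double C-prenylation at the last ring CH (1-bromo-3-methylbut-2-ene, aq. KOH, 0 °C) should give the dearomatised 3,5-dihydroxy-4-methyl-6,6-bis(3-methylbut-2-en-1-yl)-2-(2-methylpropanoyl)cyclohexa-2,4-dien-1-one F2. Oxidative radical cyclisation (PhI(OAc)2, TEMPO, THF, −78 °C) follows: the methyl-bearing radical carbon attacks one prenyl group 5-exo, the tertiary radical is oxidised and the enol oxygen captures it. This should give racemic 16 F3, whose relative configuration is fixed by the cage. Preparative chromatography on a chiral stationary phase then gives 16, where the route is rejoined before step 10.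

2. Step 10. Hydroxide may attack the strained bridging ketone and cleave the wrong bond. The adduct may only open the ether without C–C scission. The new β-keto lactone may be saponified and lose CO2. The fallback sets out from 16 and masks the competing ketone. NaBH4 (EtOH, −40 °C) should reduce the non-conjugated bridging ketone to give the 4-hydroxy analogue of 16 F4. LiOH in aqueous THF then has only the alkoxy-bearing carbon to attack and should give the 6-hydroxy analogue of 17 F5. Swern oxidation ((COCl)2, DMSO, Et3N) returns 17.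

3. Step 12. The isobutyryl group may migrate to oxygen in place of the ring acyl group. Protonation may set the α-acyloxy ketone centre wrongly. The product enolate may add to the sulfonyl imine. The fallback sets out from 18 and separates the three events. Neutral aerobic hydroxylation (CeCl3·7H2O cat., O2, iPrOH) should give 19, this time isolated. Catalytic DBU in CH2Cl2 lets the alkoxide and both acyl-shift anions interconvert until the ring-expanded lactone accumulates, as 20 together with the C-6' epimer of 20 F6. Me3SiOTf/Et3N converts both into the trimethylsilyl enol ether of 20 F7, and Bu4NF/AcOH at −78 °C protonates it away from the isopropenyl group to give 20.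

**Further compounds**

F1 | step 8 | 2-methyl-1-(2,4,6-trihydroxy-3-methylphenyl)propan-1-one | CC(C)C(=O)c1c(O)cc(O)c(C)c1O
F2 | step 8 | 3,5-dihydroxy-4-methyl-6,6-bis(3-methylbut-2-en-1-yl)-2-(2-methylpropanoyl)cyclohexa-2,4-dien-1-one | CC(C)C(=O)C1=C(O)C(C)=C(O)C(CC=C(C)C)(CC=C(C)C)C1=O
F3 | step 8 | racemic 16 (both enantiomers, relative configuration as in 16) | CC(C)C(=O)C1=C2OC(C)(C)[C@H]3C[C@@](CC=C(C)C)(C1=O)C(=O)[C@@]23C.CC(C)C(=O)C1=C2OC(C)(C)[C@@H]3C[C@](CC=C(C)C)(C1=O)C(=O)[C@]23C
F4 | step 10 | 4-hydroxy analogue of 16 (bridging ketone reduced to the secondary alcohol, carbinol configuration immaterial) | CC(C)C(=O)C1=C2OC(C)(C)[C@H]3C[C@@](CC=C(C)C)(C1=O)C(O)[C@@]23C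
F5 | step 10 | 6-hydroxy analogue of 17 (ring B ketone as the secondary alcohol, carbinol configuration immaterial) | CC(C)C(=O)CC(=O)[C@]1(CC=C(C)C)C[C@@H]2C(C)(C)OC(=O)[C@]2(C)C1O
F6 | step 12 | C-6' epimer of 20 (isobutyryl trans to isopropenyl) | C=C(C)[C@@H]1C[C@]2(C[C@@H]3C(C)(C)OC(=O)[C@]3(C)C2=O)C(=O)O[C@H]1C(=O)C(C)C
F7 | step 12 | trimethylsilyl enol ether of 20 (enol double bond between C-6' and the isobutyryl carbon) | C=C(C)[C@@H]1C[C@]2(C[C@@H]3C(C)(C)OC(=O)[C@]3(C)C2=O)C(=O)OC1=C(O[Si](C)(C)C)C(C)C
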